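**Strategy.** Numbering the target as an octahydrocyclohepta[b]furan-2-one (C3a, C4–C8, C8a), the cycloheptane ring carries oxygen on the 1,4-related carbons C8a and C5 and a carbinol C7 flanked by C8–O and C6–CH3. This is the retron of a furan/oxyallyl (4+3) cycloadduct. One cycloaddition of 3-bromofuran with a 1-alkoxy-3-methyl-2-silyloxyallyl cation, released from the silyl enol ether of a mixed α-keto acetal that carries (R)-1-phenylethoxy, forms C8a–C8 and C5–C6 and four stereocentres of an 8-oxabicyclo[3.2.1]octenone. The oxygen bridge then directs the C7 addition and the C3a hydrogenation, stays on C5, and finally leaves C8a with inversion as the lactone closes.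

Key step: step 3

Assumption: 1 is taken as purchasable (otherwise it is one step from 1,1-dimethoxyacetone by LiN(i-Pr)2/MeI).
Assumption: the (R)-1-phenylethoxy group is taken to steer the furan to the cation face that gives 8 as drawn; were the sense the opposite, (S)-1-phenylethanol would be used and nothing else would change.

Bicyclic intermediates are numbered as 8-oxabicyclo[3.2.1]octanes (C1 and C5 bridgeheads, C3 the carbonyl or carbinol carbon, O8 the bridge). C1, C2, C3, C4, C5 and C7 become C8a, C8, C7, C6, C5 and C3a of the target.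

Step 1
Reactants: 1 1,1-dimethoxybutan-2-one; 2 (R)-1-phenylethanol
Product: 3 1-methoxy-1-[(1R)-1-phenylethoxy]butan-2-one (both acetal epimers)
Conditions: PPTS (cat.), toluene, 60 °C, reduced pressure (removal of MeOH)
Reagents that add atoms: none
Why: Acid-catalysed transacetalisation exchanges one methoxy group for the chiral alkoxy group, and the new acetal centre need not be controlled because it becomes planar in step 3.

Step 2
Reactants: 3 mixed acetal
Product: 5 (Z)-triethylsilyl enol ether of 3, via lithium enolate 4 (not isolated)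
Conditions: LiN(i-Pr)2, THF, −78 °C; then TESCl, −78 °C → rt
Reagents that add atoms: chlorotriethylsilane CC[Si](Cl)(CC)CC
Why: Kinetic enolisation on the ethyl side and O-silylation (silyl enol ether formation) should give the Z enol ether from the chelated α-alkoxy enolate, and the geometry is not decisive because C4 of 8 is equilibrated.

Step 3
Reactants: 5 silyl enol ether; 6 3-bromofuran
Product: 8 (1R,2R,4S,5S)-7-bromo-4-methyl-2-[(1R)-1-phenylethoxy]-8-oxabicyclo[3.2.1]oct-6-en-3-one, via oxyallyl cation 7 (not isolated)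
Conditions: 6 (3 equiv), TMSOTf (10 mol%), CH2Cl2, −95 → −78 °C; then Et3N, CH2Cl2, rt
Reagents that add atoms: none
Why: TMSOTf ionises the mixed acetal (the methoxy group leaves as its silyl ether) to the 1-alkoxy-2-silyloxyallyl cation 7, which adds to the furan in a stepwise (4+3) cycloaddition; the closest known reaction type is the low-temperature (4+3) cycloaddition of furans with α-alkoxy silyloxyallyl cations generated from silyl enol ethers of α-keto acetals. The furan carbon next to bromine attacks the oxocarbenium carbon (C1–C2 bond of 8) and the silyl enol ether then adds to the furan-derived oxocarbenium ion (C4–C5 bond) in a 7-(enolendo)-exo-trig Mukaiyama-type closure, which completes the cycloheptenone and with it the bridged tetrahydropyranone. C1 and C5 are cis because both bonds form on one face of the furan, whose oxygen becomes the bridge; the C2 alkoxy and C4 methyl groups end equatorial (trans to the bridge), since the compact closure and the Et3N equilibration of the two enolisable centres converge on this most stable ketone. The absolute sense is set by the 1-phenylethyl group, whose phenyl ring covers one face of the cation so that the furan adds to the other. The step needs regioselectivity (alkoxy carbon bonded to the furan carbon next to bromine), secured by the bromine lone pair that makes this α-carbon the more nucleophilic one, and facial selectivity, secured by the auxiliary at low temperature.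

Step 4
Reactants: 8 bromo cycloadduct; 9 di-tert-butyl malonate
Product: 10 di-tert-butyl 2-{4-methyl-3-oxo-2-[(1R)-1-phenylethoxy]-8-oxabicyclo[3.2.1]oct-6-en-7-yl}malonate
Conditions: Pd2(dba)3 (2.5 mol%), P(t-Bu)3·HBF4 (10 mol%), K3PO4, toluene, 70 °C
Reagents that add atoms: none
Why: Palladium-catalysed α-vinylation of the malonate with the vinyl bromide (enolate cross-coupling) should attach the future lactone carbons to C7; phosphate and malonate are too weakly basic to open the β-alkoxy ketone, and any epimerisation at C2 or C4 only returns the diequatorial ketone.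

Step 5
Reactants: 10 vinyl malonate
Product: 12 di-tert-butyl 2-(2-hydroxy-4-methyl-3-oxo-8-oxabicyclo[3.2.1]octan-7-yl)malonate (7-endo), via saturated 1-phenylethyl ether 11 (not isolated)
Conditions: H2 (1 atm), Pd on carbon (10 wt% Pd), EtOH/EtOAc, rt
Reagents that add atoms: none
Why: Heterogeneous hydrogenation should deliver hydrogen to the exo face of the C6–C7 double bond (the face of the oxygen bridge), so that the malonyl group becomes endo (sets C3a of the target), and hydrogenolysis of the benzylic ether on the same catalyst frees the C2 hydroxyl.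

Step 6
Reactants: 13 (S)-but-3-yn-2-ol
Product: 14 (S)-tert-butyl(but-3-yn-2-yloxy)diphenylsilane
Conditions: TBDPSCl, imidazole, DMF, rt
Reagents that add atoms: tert-butylchlorodiphenylsilane CC(C)(C)[Si](Cl)(c1ccccc1)c1ccccc1
Why: Silyl ether formation on the secondary alcohol (protection) does not involve the stereocentre.

Step 7
Reactants: 12 hydroxy ketone; 14 silylated butynol
Product: 16 di-tert-butyl 2-{3-[(3S)-3-(tert-butyldiphenylsilyloxy)but-1-yn-1-yl]-2,3-dihydroxy-4-methyl-8-oxabicyclo[3.2.1]octan-7-yl}malonate, via lithium acetylide 15 (not isolated)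
Conditions: 14 (4 equiv), n-BuLi (4 equiv), THF, −78 °C; then 12, −78 → −30 °C; aq. NH4Cl
Reagents that add atoms: none
Why: 1,2-Addition of the lithium acetylide to the ketone (the first equivalents are used up by the hydroxyl and the malonate C–H) should occur equatorially on the exo face, because the endo face is covered by the two-carbon bridge and the endo malonyl group, which gives the axial tertiary alcohol (sets C7 of the target).

Step 8
Reactants: 16 alkynyl diol
Product: 18 di-tert-butyl 2-{3-[(3S)-3-(tert-butyldiphenylsilyloxy)butanoyl]-2,3-dihydroxy-4-methyl-8-oxabicyclo[3.2.1]octan-7-yl}malonate, via alkylidene carbonate 17 (not isolated)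
Conditions: AgOAc (10 mol%), DBU, CO2 (1 MPa), toluene, rt; then H2O, MeCN, 40 °C
Reagents that add atoms: carbon dioxide O=C=O; water O
Why: Silver-catalysed carboxylative cyclisation of the tertiary propargylic alcohol with CO2 (5-exo-dig) and hydrolysis of the alkylidene carbonate amount to a regioselective alkyne hydration that places the carbonyl on the carbon next to the carbinol.

Step 9
Reactants: 18 keto diol
Product: 20 2,3-O-cyclic sulfate of 18, via cyclic sulfite 19 (not isolated)
Conditions: SOCl2, pyridine, CH2Cl2, 0 °C; then RuCl3 (cat.), NaIO4, MeCN/H2O, 0 °C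
Reagents that add atoms: thionyl chloride O=S(Cl)Cl; sodium periodate [Na+].[O-]I(=O)(=O)=O
Why: Cyclic sulfite formation on the cis diol (axial 3-OH, equatorial 2-OH) and RuO4-catalysed oxidation give the cyclic sulfate (diol activation) without touching a stereocentre.

Step 10
Reactants: 20 cyclic sulfate; 21 (S)-2-methylbutanoic acid
Product: 24 di-tert-butyl 2-{3-[(3S)-3-(tert-butyldiphenylsilyloxy)butanoyl]-3-hydroxy-4-methyl-2-[(2S)-2-methylbutanoyloxy]-8-oxabicyclo[3.2.1]octan-7-yl}malonate (C2 inverted), via cesium (S)-2-methylbutanoate 22 (not isolated), via cesium alkyl sulfate 23 (not isolated)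
Conditions: 21, Cs2CO3, DMF, 50 °C; then H2SO4 (cat.), H2O, THF, rt
Reagents that add atoms: none
Why: SN2 opening of the cyclic sulfate by the carboxylate at the secondary carbon C2 (trans-diaxial opening, attack on the open exo face) should invert C2 and install the ester (sets C8 of the target), and the tertiary sulfate monoester is then hydrolysed with S–O cleavage so that C3 keeps its configuration.

Step 11
Reactants: 24 ester
Product: 27 α-carboxy lactone (cis-fused; 5-OH free), via tris(trimethylsilyl) derivative 25 (not isolated), via silylated lactone 26 (not isolated)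
Conditions: TMSOTf (5 equiv), 2,6-lutidine (3 equiv), CH2Cl2, 0 °C → rt; then 1 M HCl, THF, 0 °C
Reagents that add atoms: none
Why: Proposed new method: TMSOTf should turn both tert-butyl esters into silyl esters and silylate the bridging ether oxygen; the carbonyl oxygen of one endo silyl ester, held anti to the C1–O8 bond, then opens the silyloxonium ion by 5-exo-tet SN2 attack at C1, so that the lactone oxygen enters with inversion (cis-fused lactone, C8a of the target) while the former bridge oxygen stays on C5 as its silyl ether and the silyl cation is passed on, and aqueous acid frees the hydroxyls and the second carboxyl; the closest known reaction type is the cleavage of cyclic ethers through silyloxonium ions (TMSI or silyl triflates) and the acid-promoted opening of oxygen-bridged bicycles by external nucleophiles with inversion.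

Step 12
Reactants: 27 α-carboxy lactone
Product: 29 side-chain O-TBDPS ether of the target, via Mannich base 28 (not isolated)
Conditions: aq. CH2O (37%), Et2NH, THF, rt; then NaOAc, AcOH, 50 °C
Reagents that add atoms: formaldehyde C=O
Why: Decarboxylative Mannich methylenation of the α-carboxy lactone (formaldehyde and diethylamine, then loss of CO2 and of the amine) should build the exocyclic methylene under nearly neutral conditions, and the unassigned α-centre becomes planar.

Step 13
Reactants: 29 silyl ether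
Product: 30 (3aS,5R,6S,7S,8S,8aR)-5,7-dihydroxy-7-[(3S)-3-hydroxybutanoyl]-6-methyl-3-methylidene-2-oxooctahydro-2H-cyclohepta[b]furan-8-yl (2S)-2-methylbutanoate
Conditions: HF·pyridine, THF/pyridine, 0 °C → rt
Reagents that add atoms: none
Why: Fluoride cleavage of the silyl ether (deprotection) under buffered acidic conditions should leave the β-hydroxy ketone, the esters and the methylene lactone untouched.

**Compound list**

1 | 1,1-dimethoxybutan-2-one | CCC(=O)C(OC)OC | starting material
2 | (R)-1-phenylethanol | C[C@@H](O)c1ccccc1 | starting material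
3 | 1-methoxy-1-[(1R)-1-phenylethoxy]butan-2-one (both epimers at the acetal carbon) | CCC(=O)C(OC)O[C@H](C)c1ccccc1 | intermediate
4 | lithium (Z)-enolate of 3 | C/C=C(\O[Li])C(OC)O[C@H](C)c1ccccc1 | intermediate
5 | triethyl{[(2Z)-1-methoxy-1-[(1R)-1-phenylethoxy]but-2-en-2-yl]oxy}silane | C/C=C(\O[Si](CC)(CC)CC)C(OC)O[C@H](C)c1ccccc1 | intermediate
6 | 3-bromofuran | Brc1ccoc1 | starting material
7 | 3-methyl-1-[(1R)-1-phenylethoxy]-2-(triethylsilyloxy)allyl cation triflate | C/C=C(\O[Si](CC)(CC)CC)C=[O+][C@H](C)c1ccccc1.[O-]S(=O)(=O)C(F)(F)F | intermediate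
8 | (1R,2R,4S,5S)-7-bromo-4-methyl-2-[(1R)-1-phenylethoxy]-8-oxabicyclo[3.2.1]oct-6-en-3-one (C2–O and C4–CH3 equatorial, trans to the O8 bridge) | O1[C@H]2C(Br)=C[C@@H]1[C@H](C)C(=O)[C@@H]2O[C@H](C)c3ccccc3 | intermediate
9 | di-tert-butyl malonate | CC(C)(C)OC(=O)CC(=O)OC(C)(C)C | starting material
10 | di-tert-butyl 2-{4-methyl-3-oxo-2-[(1R)-1-phenylethoxy]-8-oxabicyclo[3.2.1]oct-6-en-7-yl}malonate (ring configuration as in 8) | O1[C@H]2C(C(C(=O)OC(C)(C)C)C(=O)OC(C)(C)C)=C[C@@H]1[C@H](C)C(=O)[C@@H]2O[C@H](C)c3ccccc3 | intermediate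
11 | 6,7-dihydro derivative of 10, malonyl group endo (trans to O8) | O1[C@H]2[C@H](C(C(=O)OC(C)(C)C)C(=O)OC(C)(C)C)C[C@@H]1[C@H](C)C(=O)[C@@H]2O[C@H](C)c3ccccc3 | intermediate
12 | di-tert-butyl 2-(2-hydroxy-4-methyl-3-oxo-8-oxabicyclo[3.2.1]octan-7-yl)malonate (7-endo; 2-OH and 4-CH3 equatorial) | O1[C@H]2[C@H](C(C(=O)OC(C)(C)C)C(=O)OC(C)(C)C)C[C@@H]1[C@H](C)C(=O)[C@@H]2O | intermediate
13 | (S)-but-3-yn-2-ol | C#C[C@H](C)O | starting material
14 | (S)-tert-butyl(but-3-yn-2-yloxy)diphenylsilane | C#C[C@H](C)O[Si](c1ccccc1)(c1ccccc1)C(C)(C)C | intermediate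
15 | lithium acetylide of 14 | [Li]C#C[C@H](C)O[Si](c1ccccc1)(c1ccccc1)C(C)(C)C | intermediate
16 | di-tert-butyl 2-{3-[(3S)-3-(tert-butyldiphenylsilyloxy)but-1-yn-1-yl]-2,3-dihydroxy-4-methyl-8-oxabicyclo[3.2.1]octan-7-yl}malonate (3-OH axial, cis to 2-OH; alkynyl equatorial, on the side of O8) | O1[C@H]2[C@H](C(C(=O)OC(C)(C)C)C(=O)OC(C)(C)C)C[C@@H]1[C@H](C)[C@@](O)(C#C[C@H](C)O[Si](c3ccccc3)(c3ccccc3)C(C)(C)C)[C@@H]2O | intermediate
17 | (Z)-alkylidene cyclic carbonate (4-alkylidene-1,3-dioxolan-2-one spiro-fused at C3 of the bicycle; 2-OH free) | O1[C@H]2[C@H](C(C(=O)OC(C)(C)C)C(=O)OC(C)(C)C)C[C@@H]1[C@H](C)[C@]3(OC(=O)O/C3=C\[C@H](C)O[Si](c4ccccc4)(c4ccccc4)C(C)(C)C)[C@@H]2O | intermediate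
18 | di-tert-butyl 2-{3-[(3S)-3-(tert-butyldiphenylsilyloxy)butanoyl]-2,3-dihydroxy-4-methyl-8-oxabicyclo[3.2.1]octan-7-yl}malonate | O1[C@H]2[C@H](C(C(=O)OC(C)(C)C)C(=O)OC(C)(C)C)C[C@@H]1[C@H](C)[C@@](O)(C(=O)C[C@H](C)O[Si](c3ccccc3)(c3ccccc3)C(C)(C)C)[C@@H]2O | intermediate
19 | 2,3-O-cyclic sulfite of 18 (both epimers at sulfur) | O1[C@H]2[C@H](C(C(=O)OC(C)(C)C)C(=O)OC(C)(C)C)C[C@@H]1[C@H](C)[C@]3(C(=O)C[C@H](C)O[Si](c4ccccc4)(c4ccccc4)C(C)(C)C)OS(=O)O[C@H]23 | intermediate
20 | 2,3-O-cyclic sulfate of 18 | O1[C@H]2[C@H](C(C(=O)OC(C)(C)C)C(=O)OC(C)(C)C)C[C@@H]1[C@H](C)[C@]3(C(=O)C[C@H](C)O[Si](c4ccccc4)(c4ccccc4)C(C)(C)C)OS(=O)(=O)O[C@H]23 | intermediate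
21 | (S)-2-methylbutanoic acid | CC[C@H](C)C(=O)O | starting material
22 | cesium (S)-2-methylbutanoate | CC[C@H](C)C(=O)[O-].[Cs+] | intermediate
23 | cesium 3-O-sulfate of 24 | O1[C@H]2[C@H](C(C(=O)OC(C)(C)C)C(=O)OC(C)(C)C)C[C@@H]1[C@H](C)[C@@](OS(=O)(=O)[O-])(C(=O)C[C@H](C)O[Si](c3ccccc3)(c3ccccc3)C(C)(C)C)[C@H]2OC(=O)[C@@H](C)CC.[Cs+] | intermediate
24 | di-tert-butyl 2-{3-[(3S)-3-(tert-butyldiphenylsilyloxy)butanoyl]-3-hydroxy-4-methyl-2-[(2S)-2-methylbutanoyloxy]-8-oxabicyclo[3.2.1]octan-7-yl}malonate (acyloxy axial, trans to 3-OH) | O1[C@H]2[C@H](C(C(=O)OC(C)(C)C)C(=O)OC(C)(C)C)C[C@@H]1[C@H](C)[C@@](O)(C(=O)C[C@H](C)O[Si](c3ccccc3)(c3ccccc3)C(C)(C)C)[C@H]2OC(=O)[C@@H](C)CC | intermediate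
25 | bis(trimethylsilyl) ester and 3-O-trimethylsilyl ether corresponding to 24 | O1[C@H]2[C@H](C(C(=O)O[Si](C)(C)C)C(=O)O[Si](C)(C)C)C[C@@H]1[C@H](C)[C@@](O[Si](C)(C)C)(C(=O)C[C@H](C)O[Si](c3ccccc3)(c3ccccc3)C(C)(C)C)[C@H]2OC(=O)[C@@H](C)CC | intermediate
26 | trimethylsilyl ester and 5-O,7-O-bis(trimethylsilyl) ether of 27 | C[Si](C)(C)OC(=O)C1C(=O)O[C@@H]2[C@H]1C[C@@H](O[Si](C)(C)C)[C@H](C)[C@@](O[Si](C)(C)C)(C(=O)C[C@H](C)O[Si](c3ccccc3)(c3ccccc3)C(C)(C)C)[C@H]2OC(=O)[C@@H](C)CC | intermediate
27 | 7-[(3S)-3-(tert-butyldiphenylsilyloxy)butanoyl]-5,7-dihydroxy-6-methyl-8-[(2S)-2-methylbutanoyloxy]-2-oxooctahydro-2H-cyclohepta[b]furan-3-carboxylic acid (ring centres as in 30; both C3 epimers) | OC(=O)C1C(=O)O[C@@H]2[C@H]1C[C@@H](O)[C@H](C)[C@@](O)(C(=O)C[C@H](C)O[Si](c3ccccc3)(c3ccccc3)C(C)(C)C)[C@H]2OC(=O)[C@@H](C)CC | intermediate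
28 | 3-(diethylaminomethyl) derivative of 27 (Mannich base) | CCN(CC)CC1(C(O)=O)C(=O)O[C@@H]2[C@H]1C[C@@H](O)[C@H](C)[C@@](O)(C(=O)C[C@H](C)O[Si](c3ccccc3)(c3ccccc3)C(C)(C)C)[C@H]2OC(=O)[C@@H](C)CC | intermediate
29 | side-chain O-tert-butyldiphenylsilyl ether of 30 | C=C1C(=O)O[C@@H]2[C@H]1C[C@@H](O)[C@H](C)[C@@](O)(C(=O)C[C@H](C)O[Si](c3ccccc3)(c3ccccc3)C(C)(C)C)[C@H]2OC(=O)[C@@H](C)CC | intermediate
30 | (3aS,5R,6S,7S,8S,8aR)-5,7-dihydroxy-7-[(3S)-3-hydroxybutanoyl]-6-methyl-3-methylidene-2-oxooctahydro-2H-cyclohepta[b]furan-8-yl (2S)-2-methylbutanoate | C=C1C(=O)O[C@@H]2[C@H]1C[C@@H](O)[C@H](C)[C@@](O)(C(=O)C[C@H](C)O)[C@H]2OC(=O)[C@@H](C)CC | target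

**Step count.** Total: 13 steps. Longest linear sequence: 12 steps (steps 1–5 and 7–13).

**Steps most likely to fail**

1. Step 11 (Proposed new method). The silyloxonium ion may not be opened by the weakly nucleophilic silyl ester; on forcing, ionisation at the tertiary silyl ether or elimination in the β-silyloxy ketone may take over. The fallback uses known chemistry, sets out from 24 and comes back at 27. Me2BBr (CH2Cl2, −78 → 0 °C) should cleave the bridging ether by bromide attack at C5, the bridgehead that is neither flanked by the acyloxy carbon nor covered on its endo face by the malonyl group. This gives the trans-bromohydrin F1 (C5–Br inverted, C1–OH kept). TFA removes both tert-butyl groups to give the diacid F2. Mitsunobu lactonisation (PPh3, DIAD) closes the γ-lactone with inversion at the carbinol carbon to give the bromo lactone acid F3. KNO2 in DMSO then exchanges bromide for hydroxyl with a second inversion at C5 and returns 27.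

2. Step 3 (key step). The first bond may form at the methyl-bearing terminus of the cation instead of the alkoxy-bearing one, which would reverse the regiochemistry steered by bromine. The deactivated bromofuran may also react only above −78 °C, where facial control by the auxiliary erodes. The fallback sets out from 6 and 9 and comes back at 10. Palladium-catalysed arylation of 9 with 6 (Pd2(dba)3, P(t-Bu)3·HBF4, K3PO4) gives di-tert-butyl 2-(furan-3-yl)malonate F4, a more electron-rich diene whose free C5 is the more reactive α-carbon. Its cycloaddition with 5 under the conditions of step 3 should give 10 directly, so that step 4 falls away.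

3. Step 10. Substitution at C2, next to the quaternary carbinol carbon, may be slow, so that attack of the carboxylate at sulfur or base-induced loss of the silyloxy group from the β-silyloxy ketone competes. The fallback sets out from 16 and comes back at 24. Dess–Martin oxidation of the secondary C2 alcohol gives the 2-ketone F5. Hydroxyl-directed reduction with Me4NBH(OAc)3 should deliver hydride from the axial C3 oxygen to the endo face and give the axial alcohol F6. Yamaguchi esterification with 21 gives the ester F7, and hydration of the alkyne as in step 8 returns 24.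

Further compounds
F1 | step 11 | trans-bromohydrin from ether cleavage of 24 (C5–Br, C1–OH; di-tert-butyl malonate intact) | O[C@H]2[C@H](C(C(=O)OC(C)(C)C)C(=O)OC(C)(C)C)C[C@H](Br)[C@H](C)[C@@](O)(C(=O)C[C@H](C)O[Si](c3ccccc3)(c3ccccc3)C(C)(C)C)[C@H]2OC(=O)[C@@H](C)CC
F2 | step 11 | malonic diacid of F1 | O[C@H]2[C@H](C(C(=O)O)C(=O)O)C[C@H](Br)[C@H](C)[C@@](O)(C(=O)C[C@H](C)O[Si](c3ccccc3)(c3ccccc3)C(C)(C)C)[C@H]2OC(=O)[C@@H](C)CC
F3 | step 11 | 5-bromo-5-deoxy analogue of 27 with inverted C5 (bromo lactone acid) | OC(=O)C1C(=O)O[C@@H]2[C@H]1C[C@H](Br)[C@H](C)[C@@](O)(C(=O)C[C@H](C)O[Si](c3ccccc3)(c3ccccc3)C(C)(C)C)[C@H]2OC(=O)[C@@H](C)CC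
F4 | step 3 | di-tert-butyl 2-(furan-3-yl)malonate | CC(C)(C)OC(=O)C(c1ccoc1)C(=O)OC(C)(C)C
F5 | step 10 | 2-ketone from oxidation of 16 | O1[C@H]2[C@H](C(C(=O)OC(C)(C)C)C(=O)OC(C)(C)C)C[C@@H]1[C@H](C)[C@@](O)(C#C[C@H](C)O[Si](c3ccccc3)(c3ccccc3)C(C)(C)C)C2=O
F6 | step 10 | C2 epimer of 16 (2-OH axial, trans to 3-OH) | O1[C@H]2[C@H](C(C(=O)OC(C)(C)C)C(=O)OC(C)(C)C)C[C@@H]1[C@H](C)[C@@](O)(C#C[C@H](C)O[Si](c3ccccc3)(c3ccccc3)C(C)(C)C)[C@H]2O
F7 | step 10 | 2-O-[(2S)-2-methylbutanoyl] ester of F6 (alkyne analogue of 24) | O1[C@H]2[C@H](C(C(=O)OC(C)(C)C)C(=O)OC(C)(C)C)C[C@@H]1[C@H](C)[C@@](O)(C#C[C@H](C)O[Si](c3ccccc3)(c3ccccc3)C(C)(C)C)[C@H]2OC(=O)[C@@H](C)CC
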